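in all of them: substrate 0.80 M
- beta: coupling partner 0.32 M; run made earlier
- delta: coupling partner 1.3 M; run made earlier
- flask: coupling partner 0.640 M; time 25 d

| run | time / d | other conformer / % | target / % | substrate / % | isomer of the product / % | side product / % |
|---|---|---|---|---|---|---|
| beta | 1.67 | 40.6 | 4.7 | 41.9 | 12.3 | 3.2 |
| beta | 4.00 | 33.8 | 5.3 | 33.9 | 19.1 | 6.5 |
| beta | 8.00 | 27.8 | 4.8 | 28.8 | 24.8 | 13.5 |
| beta | 20.0 | 24.7 | 1.7 | 25.3 | 27.0 | 22.5 |
| delta | 1.67 | 21.1 | 15.8 | 20.7 | 36.9 | 4.5 |
| delta | 4.00 | 7.8 | 19.1 | 7.5 | 52.8 | 10.6 |
| delta | 8.00 | 1.9 | 21.9 | 1.4 | 60.4 | 14.7 |
| delta | 20.0 | 0 | 22.5 | 0.2 | 62.7 | 15.9 |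

(readings scatter by 0.5 percentage points)
* the species in which most of what was charged as substrate, at 25 d sits (other conformer / side product / isomer of the product / substrate / target)
* the largest share itself, whichever of these holds it, in percent of the substrate charged
- percent here means substrate units held: one side product counts as two
- the numbers in the tables scatter with a standard deviation of 0.5 percentage points
- a reading or a percentage of target counts all its forms, free or not

- The pitfall in these tables was to add the side product at its printed percent, because in the beta run isomer, target and side product then came to 51.2 %, above the 40.0 % that the coupling partner was worth, whereas with half the side product they came to 40.0 %.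
- Of coupling partner so counted, the isomer took 0.676 in the beta run and 0.673 in the delta run, as read at their last readings, though the charges of coupling partner differed by a factor of 4.06.
- I therefore folded the charges into one number, the isomer yield per full charge of coupling partner, that share times charged [coupling partner] over charged [substrate], which for this flask is 0.541; as long as that share holds, the isomer is this number times the fraction of coupling partner not left.
- One number was not enough, for it does not say what fraction of coupling partner is left: by the readings the beta run still had 0.0912 of its charge at 8.00 d, and I guessed, as an estimate and not a bound, no more than this for the flask, which runs 3.12 times as long, so I reckoned 49.2 % to 54.1 % of isomer.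
- The forecast, counting the side product “with no extra partner”, said isomer of the product at 51 %, inside my range.

    substrate ⇌ other conformer (K = 0.970, k = 1.73 × 10⁻⁴ s⁻¹)
    substrate + coupling partner → target (k = 3.51 × 10⁻⁶ L mol⁻¹ s⁻¹)
    coupling partner + other conformer → isomer of the product (k = 7.89 × 10⁻⁶ L mol⁻¹ s⁻¹)
    substrate + target → side product (k = 7.11 × 10⁻⁶ L mol⁻¹ s⁻¹)
    crystals ⇌ target, rate k5*(cs5 - [target]) while solid is left; crystals form when [target] > cs5 (solubility = 0.670 M, k = 8.71 × 10⁻⁵ s⁻¹)

- The flask gave isomer of the product at 50.4 % with 7.2 % of its coupling partner left, and the number gives 50.2 %; the neighbour with 0.16 M, where coupling partner was the limiting reagent at 0.049 % left, gives 13.5 % against a simulated 13.6 %. In the flask at 0.0273 d, other conformer fell back 36 times faster than it went on. At 25.0 d the flask held 4.90 % of other conformer beside 5.05 % of substrate.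

Readings and results were generated by integration on assumed constants; scatter was added.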